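## Structural features

The target is a 2-aryl-3-(hydroxymethyl)-2,3-dihydrobenzofuran. Ring C is a five-membered cyclic ether (O–C7–C8–C3'–C4') fused through C3'–C4' to the arene ring B, and C7 carries ring A (3,4,5-trimethoxyphenyl). Ring B is tetrasubstituted: the ring oxygen on C4', a methoxy group on C5', C8 on C3' and an (E)-3-hydroxyprop-1-enyl chain on C1'. The only stereocentres, C7 (R, a benzylic ether carbon) and C8 (S, bearing C9H2OH), are neighbours, with aryl and hydroxymethyl trans on ring C. Fragile points are the benzylic aryl ether bond C7–O (acid can ionise it and scramble C7; hydrogenolysis cleaves it), the electron-rich cinnamyl-type allylic alcohol (acid, oxidants, hydrogenation) and two electron-rich arenes that make electrophilic substitution unselective. The real difficulty is absolute and relative control of the C7/C8 pair together with regiocontrolled substitution of ring B. The key step exploits the fact that O–C7–C8(–C9–O) is a syn aldol pattern whose C7 oxygen already is the ring oxygen. Only the aryl bond O–C4' is then missing, and it can be made by displacing fluoride on ring B without touching either stereocentre. A second useful feature is that C1'–H is the only aromatic hydrogen with a hydrogen on both sides.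

## Logic of the disconnections

18 ⇒ 16 + 17. The C1'–C7' bond is cut. It joins two sp2 carbons, and the three-carbon chain can arrive with its E geometry and its hydroxyl already in place. This removes any redox or deprotection after the coupling. The forward step must be a stereoretentive cross-coupling mild enough for two free hydroxyls and for the C7–O bond.

16 ⇒ 13. The C1'–B bond is cut back to C1'–H. That hydrogen is the only one on either arene without an ortho substituent, so ring B need not carry a handle through the synthesis and the simple acid 1 suffices. The forward step must discriminate five aromatic C–H bonds on steric grounds and tolerate the primary hydroxyl.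

13 ⇒ 12. The O9–CPh3 bond is cut. The triphenylmethyl group has nine unhindered phenyl C–H bonds that would compete in the borylation, so it must leave first. The forward step needs acid mild enough not to ionise C7–O.

12 ⇒ 10 (through 11). The aryl ether bond O–C4' is cut; this is the strategic disconnection. It opens ring C without touching a stereocentre and turns a bicyclic ether into an acyclic syn 1,3-diol monoether with the C7–O bond already in place. The forward step needs a leaving group on C4' fit for addition–elimination (fluorine) and an O9 that is inert and immobile. A silyl ether on O9 is avoided for two reasons: it sits 1,3 to the C7 alkoxide and could migrate to it, and the fluoride set free could cleave it. Either event would expose a primary alkoxide able to close an isomeric five-membered ring through O9. A triphenylmethyl ether can do neither.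

10 ⇒ 9. The O9–CPh3 bond is cut to the free diol. The forward step must select the primary hydroxyl over the hindered C7 carbinol, which the bulk of the triphenylmethyl cation secures.

9 ⇒ 8. C9 is returned to the acyl oxidation level and the C9–N bond to the auxiliary is restored. The forward step is a reductive cleavage that must avoid retro-aldol and epimerisation at the acidic C8.

8 ⇒ 4 + 5 (through 6 and 7). The C7–C8 bond is cut. This is the only step that creates stereocentres, and it sets both at once from two achiral carbon partners. The forward step needs a Z enolate for the syn relation and the R auxiliary for the (7R,8S) sense.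

4 ⇒ 1 + 2 (through 3). The N–acyl bond is cut to the purchasable acid and auxiliary. The forward step must activate an arylacetic acid without forming the ketene.

## Other disconnections considered

Alternative 1: The cut removes both aryl–carbon bonds of the two-carbon bridge, C7–C1 (ring A) and C8–C3' (ring B), leaving a three-carbon alkenyl boronate.

- **Forward step.** 3,4,5-Trimethoxyphenyllithium A2 would add to boron of the (E)-alkenyl pinacol boronate A1. The arylpalladium species from the ring B bromide A3 with Pd(OAc)2 and MandyPhos would bind the alkene of the ate complex and trigger a 1,2-shift of ring A from boron to C7. Reductive elimination would then deliver ring B to C8, giving the boronate A4.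
- **In its favour.** Both C–C bonds and both stereocentres would come from one catalytic enantioselective step, and the relative configuration would follow from the alkene geometry. Ring B arrives fully substituted, C1' acrylate included, so no late C–H functionalisation is needed. On convergence and on economy of the chiral controller this plan is the better one.
- **Against it here.** A1 is a 1,2-disubstituted alkenyl boronate, the class in which direct Suzuki–Miyaura transfer of the alkenyl group competes most with the metallate shift. A3 holds an acrylate that can insert into the arylpalladium bond or accept any A2 not bound to boron, and the bromide released slows the cationic palladium pathway.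
- **Structural problem.** A4 does not contain ring C, and its ring oxygen must be O4' of ring B, not an oxygen introduced at C7. Oxidation of the C–B bond with retention would give the alcohol A5, which has the same syn arrangement as 10. An invertive closure through O4' would then lead to the cis ring. The configuration drawn for A4 therefore fits the trans target only if closure runs through the C7 benzylic cation under thermodynamic control; otherwise the C7 epimer (from the Z isomer of A1) is the correct intermediate.
- **Comparison.** In either case the C7 centre made in the key step is inverted or erased, whereas the chosen plan keeps the aldol C7–O bond to the end. After A4, oxidation, acetal removal, ring closure, ester reduction and desilylation would still be needed, besides making A1 and A3, so the step count would be no lower than eight.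

Alternative 2: The cut is the C7–C8 bond of ring C, with O4'–C7 already present as a 3,4,5-trimethoxybenzyl ether of ring B.

- **Forward step.** Rh2(S-PTTL)4 would turn the aryldiazoacetate A6 into a dirhodium carbene at C8, which would insert into the benzylic C7–H bond and give the cis ester A7.
- **In its favour.** Induction is catalytic. The C–H bond attacked is activated by the ether oxygen and by an electron-rich ring, the best case for this insertion. C9 is delivered as an ester and C1' as a bromide, so the chain could be added by a Mizoroki–Heck reaction and both esters reduced together. On the catalytic chiral controller and on the C1' handle (no reliance on site-selective C–H borylation) this plan is the better one.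
- **Against it.** The insertion favours the cis ring, so C8 must be epimerised through the ester enolate. That enolate can also expel the O4' phenoxide from C7 (E1cB opening of ring C), which would endanger C7. The diazo compound adds a diazo-transfer step and a safety burden. Oxonium ylide formation at the ether oxygen and carbene attack on the electron-rich rings are competing paths. A6 needs an arylacetic ester of the 5-bromo-2-hydroxy-3-methoxyphenyl series, itself several steps from purchasable aldehydes.
- **Comparison.** The chosen plan gives the trans ring directly and never places an acidifying group on C8 once ring C exists. In step count the two plans would be about equal (eight to nine).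

Alternative 3: The cut takes out C7–C8 and O4'–C7 together: a [4+1] assembly of ring C from a four-atom ortho-quinone methide (O4', C4', C3', C8) and C7 as a one-carbon ylide unit.

- **Forward step.** Cs2CO3 would eliminate sulfinate from the phenolic sulfone A8 and deprotonate the benzylsulfonium salt A9. A9 is drawn with a C2-symmetric thiolane as one possible chiral sulfide; which enantiomer is required would have to be established. The ylide carbon would add to C8 and the phenoxide would then displace the sulfide at C7 in an SN2 step, giving A10.
- **In its favour.** Two bonds, ring C and both stereocentres come in one operation. The anti betaine closes to the trans ring, so on diastereocontrol it is the equal of the chosen plan. The C1' bromide is present from the start, and the chiral sulfide is recoverable like the oxazolidinone. On convergence and probably on step count (about seven) it is the better plan.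
- **Against it.** Absolute control rests on face selection when a semi-stabilised ylide adds to a transient planar quinone methide whose C8 substituent is a small alkyl-type group. That is a less differentiated case than the aryl-substituted quinone methides usually used. A quinone methide with hydrogens on C9 can tautomerise to the ortho-hydroxystyrene (here a silyl enol ether) and leave the reaction. The electron-rich benzylsulfonium salt is a weak carbon acid, so ylide formation with carbonate may lag behind quinone methide formation and allow its dimerisation. A8 is not a trivial starting point.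
- **Comparison.** The chosen plan is linear, but it takes its absolute configuration from a boron aldol transition state that is far better understood.

Key step: step 5

Assumption: 17 is treated as a catalogue reagent (otherwise one step from propargyl alcohol by hydrostannylation and iododestannylation). Atom labels follow neolignan numbering: C7–C8–C9 bridge, unprimed ring A, primed ring B.

## Route

Step 1
Reactants: 1 (2-fluoro-3-methoxyphenyl)acetic acid; 2 (R)-4-benzyloxazolidin-2-one
Product: 4 (R)-4-benzyl-3-[2-(2-fluoro-3-methoxyphenyl)acetyl]oxazolidin-2-one, via mixed pivalic anhydride 3 (not isolated)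
Conditions: PivCl, Et3N, THF, −20 °C; then LiCl, 2, −20 °C → rt
Reagents that add atoms: none
Why: N-acylation through the mixed pivalic anhydride; LiCl lets the neutral oxazolidinone be acylated at the less hindered arylacetyl carbonyl, which avoids a strong base and the ketene pathway open to arylacetyl chlorides. No stereocentre is formed.

Step 2
Reactants: 4 (R)-4-benzyl-3-[2-(2-fluoro-3-methoxyphenyl)acetyl]oxazolidin-2-one; 5 3,4,5-trimethoxybenzaldehyde
Product: 8 (R)-4-benzyl-3-[(2R,3R)-2-(2-fluoro-3-methoxyphenyl)-3-hydroxy-3-(3,4,5-trimethoxyphenyl)propanoyl]oxazolidin-2-one, via dibutylboron Z-enolate 6 (not isolated), via dibutylboron aldolate 7 (not isolated)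
Conditions: Bu2BOTf, iPr2NEt, CH2Cl2, 0 °C; then 5, −78 → 0 °C; then pH 7 buffer, MeOH, 30% H2O2, 0 °C
Reagents that add atoms: none
Why: Evans syn-aldol reaction: the Z boron enolate reacts through a closed Zimmerman–Traxler chair, which fixes the syn C7/C8 relation. With the auxiliary carbonyl turned away from the enolate oxygen, the aldehyde is taken on the face opposite the benzyl group of the R auxiliary, which should set C8 and C7 as (2R,3R), the 7R,8S array of the target. Oxidative work-up frees the aldol from boron.

Step 3
Reactants: 8 (R)-4-benzyl-3-[(2R,3R)-2-(2-fluoro-3-methoxyphenyl)-3-hydroxy-3-(3,4,5-trimethoxyphenyl)propanoyl]oxazolidin-2-one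
Product: 9 (1R,2S)-2-(2-fluoro-3-methoxyphenyl)-1-(3,4,5-trimethoxyphenyl)propane-1,3-diol
Conditions: LiBH4, THF, 0 °C
Reagents that add atoms: none
Why: Reductive cleavage of the N-acyl oxazolidinone: hydride attacks the exocyclic imide carbonyl and releases 2 for reuse, while the low temperature and weakly basic hydride spare the retro-aldol and C8 epimerisation pathways. Neither stereocentre is touched; the C8 descriptor changes from R to S only because C9 drops in CIP rank.

Step 4
Reactants: 9 (1R,2S)-2-(2-fluoro-3-methoxyphenyl)-1-(3,4,5-trimethoxyphenyl)propane-1,3-diol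
Product: 10 (1R,2S)-2-(2-fluoro-3-methoxyphenyl)-1-(3,4,5-trimethoxyphenyl)-3-(triphenylmethoxy)propan-1-ol
Conditions: TrCl, Et3N, DMAP (cat.), CH2Cl2, rt
Reagents that add atoms: trityl chloride, ClC(c1ccccc1)(c1ccccc1)c1ccccc1
Why: Tritylation is confined to the primary hydroxyl on steric grounds, leaving the C7 carbinol (flanked by ring A and the C8 aryl branch) free. The trityl ether is chosen because it cannot migrate to a neighbouring alkoxide and is inert to fluoride.

Step 5
Reactants: 10 (1R,2S)-2-(2-fluoro-3-methoxyphenyl)-1-(3,4,5-trimethoxyphenyl)-3-(triphenylmethoxy)propan-1-ol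
Product: 12 (2R,3S)-7-methoxy-2-(3,4,5-trimethoxyphenyl)-3-[(triphenylmethoxy)methyl]-2,3-dihydro-1-benzofuran, via potassium alkoxide 11 (not isolated)
Conditions: KN(SiMe3)2 (1.2 equiv), THF–DMPU (3:1), 0 °C → 70 °C
Reagents that add atoms: none
Why: KN(SiMe3)2 deprotonates the only hydroxyl of 10 to the potassium alkoxide 11, which DMPU keeps loosely ion-paired. The alkoxide oxygen adds to C4' of ring B ipso to fluorine and fluoride leaves through a Meisenheimer-type transition state (addition–elimination, probably close to concerted on this unactivated ring); the closest known reaction type is the intramolecular alkoxide SNAr of ortho-fluoroaryl alcohols to 2,3-dihydrobenzofurans. Ring C closes in the 5-exo-trig mode, the O–C4' bond forming while negative charge is pushed onto C3', C5' and C1' outside the new ring. No stereocentre is formed: C7 and C8 are spectators, and because the aldol C7–O bond is kept, the syn relation of 10 becomes the trans relation of aryl and CH2OTr in 12 with 7R,8S unchanged. The only selectivity needed is O7 against O9, and the trityl ether secures it, since it can neither migrate to the adjacent alkoxide nor be cleaved by the fluoride released. Both positions ortho to fluorine are substituted, so an aryne pathway is closed; the C5' methoxy group slows the substitution, hence the heating.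

Step 6
Reactants: 12 (2R,3S)-7-methoxy-2-(3,4,5-trimethoxyphenyl)-3-[(triphenylmethoxy)methyl]-2,3-dihydro-1-benzofuran
Product: 13 [(2R,3S)-7-methoxy-2-(3,4,5-trimethoxyphenyl)-2,3-dihydro-1-benzofuran-3-yl]methanol
Conditions: TsOH·H2O (10 mol %), MeOH–CH2Cl2 (1:1), rt
Reagents that add atoms: none
Why: Acid-catalysed solvolysis of the trityl ether through the trityl cation, trapped by methanol; the C7–O bond of ring C ionises far less readily and should stay closed. The trityl group must go here because its unhindered phenyl C–H bonds would compete in step 7.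

Step 7
Reactants: 13 [(2R,3S)-7-methoxy-2-(3,4,5-trimethoxyphenyl)-2,3-dihydro-1-benzofuran-3-yl]methanol
Product: 16 [(2R,3S)-7-methoxy-5-(4,4,5,5-tetramethyl-1,3,2-dioxaborolan-2-yl)-2-(3,4,5-trimethoxyphenyl)-2,3-dihydro-1-benzofuran-3-yl]methanol, via O-boryl ether 14 (not isolated), via O-boryl aryl boronate 15 (not isolated)
Conditions: HBpin (1.1 equiv), [Ir(cod)(OMe)]2 (1.5 mol %), dtbpy (3 mol %), THF, rt; then B2pin2 (1.0 equiv), 65 °C; then MeOH, rt
Reagents that add atoms: bis(pinacolato)diboron, CC1(C)OB(OC1(C)C)B1OC(C)(C)C(C)(C)O1; pinacolborane, [H]B1OC(C)(C)C(C)(C)O1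
Why: Iridium-catalysed aromatic C–H borylation through a tris(boryl) complex of trivalent iridium, governed by sterics: C1'–H is the only aromatic hydrogen with hydrogens on both sides, whereas C2'–H, C6'–H and both ring A hydrogens have at least one ortho substituent. The hydroxyl is masked in the flask as its O–Bpin ether and freed again by methanol; no stereocentre is involved.

Step 8
Reactants: 16 [(2R,3S)-7-methoxy-5-(4,4,5,5-tetramethyl-1,3,2-dioxaborolan-2-yl)-2-(3,4,5-trimethoxyphenyl)-2,3-dihydro-1-benzofuran-3-yl]methanol; 17 (E)-3-iodoprop-2-en-1-ol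
Product: 18 (−)-(7R,8S,7'E)-3,4,5,5'-tetramethoxy-4',7-epoxy-8,3'-neolign-7'-ene-9,9'-diol
Conditions: Pd(dppf)Cl2 (5 mol %), K2CO3, 1,4-dioxane–H2O (4:1), 60 °C
Reagents that add atoms: none
Why: Suzuki–Miyaura coupling: oxidative addition of the alkenyl iodide to zerovalent palladium, transmetalation from the aryl boronate and reductive elimination all proceed with retention, so the E geometry of 17 is carried into the C7'=C8' bond. Free hydroxyls are tolerated and the carbonate base does not threaten C7 or C8.

## Compound list

1 | (2-fluoro-3-methoxyphenyl)acetic acid | COc1cccc(CC(=O)O)c1F | starting material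
2 | (R)-4-benzyloxazolidin-2-one | O=C1N[C@H](Cc2ccccc2)CO1 | starting material
3 | (2-fluoro-3-methoxyphenyl)acetic pivalic anhydride | COc1cccc(CC(=O)OC(=O)C(C)(C)C)c1F | intermediate
4 | (R)-4-benzyl-3-[2-(2-fluoro-3-methoxyphenyl)acetyl]oxazolidin-2-one | COc1cccc(CC(=O)N2[C@H](Cc3ccccc3)COC2=O)c1F | intermediate
5 | 3,4,5-trimethoxybenzaldehyde | COc1cc(C=O)cc(OC)c1OC | starting material
6 | (Z)-dibutylboron enolate of 4 | CCCCB(CCCC)O/C(=C\c1cccc(OC)c1F)N1[C@H](Cc2ccccc2)COC1=O | intermediate
7 | O-dibutylboryl aldolate of 8 | COc1cc(cc(OC)c1OC)[C@H](OB(CCCC)CCCC)[C@H](C(=O)N1[C@H](Cc2ccccc2)COC1=O)c1cccc(OC)c1F | intermediate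
8 | (R)-4-benzyl-3-[(2R,3R)-2-(2-fluoro-3-methoxyphenyl)-3-hydroxy-3-(3,4,5-trimethoxyphenyl)propanoyl]oxazolidin-2-one | COc1cc(cc(OC)c1OC)[C@H](O)[C@H](C(=O)N1[C@H](Cc2ccccc2)COC1=O)c1cccc(OC)c1F | intermediate
9 | (1R,2S)-2-(2-fluoro-3-methoxyphenyl)-1-(3,4,5-trimethoxyphenyl)propane-1,3-diol | COc1cc(cc(OC)c1OC)[C@H](O)[C@H](CO)c1cccc(OC)c1F | intermediate
10 | (1R,2S)-2-(2-fluoro-3-methoxyphenyl)-1-(3,4,5-trimethoxyphenyl)-3-(triphenylmethoxy)propan-1-ol | COc1cc(cc(OC)c1OC)[C@H](O)[C@H](COC(c1ccccc1)(c1ccccc1)c1ccccc1)c1cccc(OC)c1F | intermediate
11 | potassium alkoxide of 10 | COc1cc(cc(OC)c1OC)[C@H]([O-])[C@H](COC(c1ccccc1)(c1ccccc1)c1ccccc1)c1cccc(OC)c1F.[K+] | intermediate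
12 | (2R,3S)-7-methoxy-2-(3,4,5-trimethoxyphenyl)-3-[(triphenylmethoxy)methyl]-2,3-dihydro-1-benzofuran (trans) | COc1cc([C@@H]2Oc3c(OC)cccc3[C@H]2COC(c2ccccc2)(c2ccccc2)c2ccccc2)cc(OC)c1OC | intermediate
13 | [(2R,3S)-7-methoxy-2-(3,4,5-trimethoxyphenyl)-2,3-dihydro-1-benzofuran-3-yl]methanol | COc1cc([C@@H]2Oc3c(OC)cccc3[C@H]2CO)cc(OC)c1OC | intermediate
14 | O-(pinacolboryl) ether of 13 | COc1cc([C@@H]2Oc3c(OC)cccc3[C@H]2COB2OC(C)(C)C(C)(C)O2)cc(OC)c1OC | intermediate
15 | O-(pinacolboryl) ether of 16 | COc1cc([C@@H]2Oc3c(OC)cc(B4OC(C)(C)C(C)(C)O4)cc3[C@H]2COB2OC(C)(C)C(C)(C)O2)cc(OC)c1OC | intermediate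
16 | [(2R,3S)-7-methoxy-5-(4,4,5,5-tetramethyl-1,3,2-dioxaborolan-2-yl)-2-(3,4,5-trimethoxyphenyl)-2,3-dihydro-1-benzofuran-3-yl]methanol | COc1cc([C@@H]2Oc3c(OC)cc(B4OC(C)(C)C(C)(C)O4)cc3[C@H]2CO)cc(OC)c1OC | intermediate
17 | (E)-3-iodoprop-2-en-1-ol | OC/C=C/I | starting material
18 | (−)-(7R,8S,7'E)-3,4,5,5'-tetramethoxy-4',7-epoxy-8,3'-neolign-7'-ene-9,9'-diol | COc1cc([C@@H]2Oc3c(OC)cc(/C=C/CO)cc3[C@H]2CO)cc(OC)c1OC | target

## Step count and least certain steps

Total: 8 steps. Longest linear sequence: 8 steps (1 to 18); 2, 5 and 17 enter as purchased partners.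

Step 5 (key step). The substitution may be too slow on a ring that has no acceptor and a methoxy group beside fluorine. At the temperature needed, the alkoxide and excess amide base could then be consumed by attack on the solvent, by O-demethylation of an aryl methyl ether or by slow degradation before ring C has closed. The fallback forms the same O–C4' bond by palladium-catalysed aryl ether formation on a bromide. It sets out from 2 and 5. Purchased (2-bromo-3-methoxyphenyl)acetic acid is attached to 2 as in step 1 to give (R)-4-benzyl-3-[2-(2-bromo-3-methoxyphenyl)acetyl]oxazolidin-2-one F1. The boron aldol with 5 as in step 2 gives (R)-4-benzyl-3-[(2R,3R)-2-(2-bromo-3-methoxyphenyl)-3-hydroxy-3-(3,4,5-trimethoxyphenyl)propanoyl]oxazolidin-2-one F2. LiBH4 gives (1R,2S)-2-(2-bromo-3-methoxyphenyl)-1-(3,4,5-trimethoxyphenyl)propane-1,3-diol F3, and tritylation gives (1R,2S)-2-(2-bromo-3-methoxyphenyl)-1-(3,4,5-trimethoxyphenyl)-3-(triphenylmethoxy)propan-1-ol F4. Pd(OAc)2 with 2-(di-tert-butylphosphino)-1,1'-binaphthyl and Cs2CO3 in toluene at 80 °C should then close ring C by oxidative addition of zerovalent palladium into C4'–Br, alkoxide exchange and C–O reductive elimination. The route is rejoined at 12.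

Step 2. A conjugated, aryl-substituted enolate meets an electron-rich aldehyde, so the addition may be sluggish or reversible. Retro-aldol equilibration would erode the syn selectivity, and the acidic C8 position could epimerise during work-up. The fallback forms C7–C8 by acylation and sets C7 by reduction. It sets out from 1, which is attached to purchased (S)-4-benzyloxazolidin-2-one as in step 1 to give (S)-4-benzyl-3-[2-(2-fluoro-3-methoxyphenyl)acetyl]oxazolidin-2-one F5. Its sodium enolate (NaN(SiMe3)2, THF, −78 °C) is acylated with 3,4,5-trimethoxybenzoyl chloride. The chelated enolate is attacked on the face away from the benzyl group, the opposite topicity to the boron aldol, which is why the antipodal auxiliary is used. This should give (S)-4-benzyl-3-[(2R)-2-(2-fluoro-3-methoxyphenyl)-3-oxo-3-(3,4,5-trimethoxyphenyl)propanoyl]oxazolidin-2-one F6. Chelation-controlled reduction with Zn(BH4)2 (CH2Cl2, −20 °C) should give the syn alcohol (S)-4-benzyl-3-[(2R,3R)-2-(2-fluoro-3-methoxyphenyl)-3-hydroxy-3-(3,4,5-trimethoxyphenyl)propanoyl]oxazolidin-2-one F7. LiBH4 as in step 3 rejoins the route at 9.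

Step 7. Site selectivity could be lost through borylation beside the small methoxy group at C6', and the catalyst could stall if O-borylation of the hydroxyl is incomplete. The fallback uses an electronically controlled C–H functionalisation instead of a sterically controlled one. It sets out from 13. Thianthrene S-oxide, (CF3CO)2O and HBF4·OEt2 in MeCN at 0 °C should give 5-[(2R,3S)-3-(hydroxymethyl)-7-methoxy-2-(3,4,5-trimethoxyphenyl)-2,3-dihydro-1-benzofuran-5-yl]thianthren-5-ium tetrafluoroborate F8. Substitution should go para to the ring oxygen at C1', because the two free positions of ring A are each flanked by two substituents and closed to so bulky an electrophile. The hydroxyl is trifluoroacetylated in passing and freed on NaHCO3/MeOH work-up. Pd(dppf)Cl2, B2pin2 and KOAc in dioxane at 60 °C then exchange the sulfonium group for Bpin, and the route is rejoined at 16.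

Step 8. Protodeboronation of the electron-rich aryl boronate in aqueous base could outrun transmetalation, and the iodoallyl alcohol could isomerise on palladium. The fallback builds the chain by an oxidative Heck reaction followed by reduction. It sets out from 16. Pd(OAc)2, 2,9-dimethyl-1,10-phenanthroline, methyl acrylate and O2 (1 atm) in DMF at 50 °C should give methyl (E)-3-[(2R,3S)-3-(hydroxymethyl)-7-methoxy-2-(3,4,5-trimethoxyphenyl)-2,3-dihydro-1-benzofuran-5-yl]prop-2-enoate F9, with E geometry from syn carbopalladation and syn β-hydride elimination on divalent palladium. DIBAL-H (CH2Cl2, −78 °C) reduces the ester in the 1,2 sense, and the route is rejoined at 18.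

## Further compounds

F1 | step 5 | (R)-4-benzyl-3-[2-(2-bromo-3-methoxyphenyl)acetyl]oxazolidin-2-one | COc1cccc(CC(=O)N2[C@H](Cc3ccccc3)COC2=O)c1Br
F2 | step 5 | (R)-4-benzyl-3-[(2R,3R)-2-(2-bromo-3-methoxyphenyl)-3-hydroxy-3-(3,4,5-trimethoxyphenyl)propanoyl]oxazolidin-2-one | COc1cc(cc(OC)c1OC)[C@H](O)[C@H](C(=O)N1[C@H](Cc2ccccc2)COC1=O)c1cccc(OC)c1Br
F3 | step 5 | (1R,2S)-2-(2-bromo-3-methoxyphenyl)-1-(3,4,5-trimethoxyphenyl)propane-1,3-diol | COc1cc(cc(OC)c1OC)[C@H](O)[C@H](CO)c1cccc(OC)c1Br
F4 | step 5 | (1R,2S)-2-(2-bromo-3-methoxyphenyl)-1-(3,4,5-trimethoxyphenyl)-3-(triphenylmethoxy)propan-1-ol | COc1cc(cc(OC)c1OC)[C@H](O)[C@H](COC(c1ccccc1)(c1ccccc1)c1ccccc1)c1cccc(OC)c1Br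
F5 | step 2 | (S)-4-benzyl-3-[2-(2-fluoro-3-methoxyphenyl)acetyl]oxazolidin-2-one | COc1cccc(CC(=O)N2[C@@H](Cc3ccccc3)COC2=O)c1F
F6 | step 2 | (S)-4-benzyl-3-[(2R)-2-(2-fluoro-3-methoxyphenyl)-3-oxo-3-(3,4,5-trimethoxyphenyl)propanoyl]oxazolidin-2-one | COc1cc(cc(OC)c1OC)C(=O)[C@H](C(=O)N1[C@@H](Cc2ccccc2)COC1=O)c1cccc(OC)c1F
F7 | step 2 | (S)-4-benzyl-3-[(2R,3R)-2-(2-fluoro-3-methoxyphenyl)-3-hydroxy-3-(3,4,5-trimethoxyphenyl)propanoyl]oxazolidin-2-one | COc1cc(cc(OC)c1OC)[C@H](O)[C@H](C(=O)N1[C@@H](Cc2ccccc2)COC1=O)c1cccc(OC)c1F
F8 | step 7 | 5-[(2R,3S)-3-(hydroxymethyl)-7-methoxy-2-(3,4,5-trimethoxyphenyl)-2,3-dihydro-1-benzofuran-5-yl]thianthren-5-ium tetrafluoroborate | COc1cc([C@@H]2Oc3c(OC)cc([S+]4c5ccccc5Sc5ccccc45)cc3[C@H]2CO)cc(OC)c1OC.F[B-](F)(F)F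
F9 | step 8 | methyl (E)-3-[(2R,3S)-3-(hydroxymethyl)-7-methoxy-2-(3,4,5-trimethoxyphenyl)-2,3-dihydro-1-benzofuran-5-yl]prop-2-enoate | COc1cc([C@@H]2Oc3c(OC)cc(/C=C/C(=O)OC)cc3[C@H]2CO)cc(OC)c1OC
A1 | alternative 1 | (E)-tert-butyldimethyl{[3-(4,4,5,5-tetramethyl-1,3,2-dioxaborolan-2-yl)prop-2-en-1-yl]oxy}silane | CC(C)(C)[Si](C)(C)OC/C=C/B1OC(C)(C)C(C)(C)O1
A2 | alternative 1 | 3,4,5-trimethoxyphenyllithium | [Li]c1cc(OC)c(OC)c(OC)c1
A3 | alternative 1 | methyl (E)-3-[3-bromo-5-methoxy-4-(methoxymethoxy)phenyl]prop-2-enoate | COCOc1c(Br)cc(/C=C/C(=O)OC)cc1OC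
A4 | alternative 1 | methyl (E)-3-{3-[(1R,2S)-3-(tert-butyldimethylsilyloxy)-1-(4,4,5,5-tetramethyl-1,3,2-dioxaborolan-2-yl)-1-(3,4,5-trimethoxyphenyl)propan-2-yl]-5-methoxy-4-(methoxymethoxy)phenyl}prop-2-enoate | COc1cc(cc(OC)c1OC)[C@H](B1OC(C)(C)C(C)(C)O1)[C@H](CO[Si](C)(C)C(C)(C)C)c1cc(/C=C/C(=O)OC)cc(OC)c1OCOC
A5 | alternative 1 | methyl (E)-3-{3-[(1R,2S)-3-(tert-butyldimethylsilyloxy)-1-hydroxy-1-(3,4,5-trimethoxyphenyl)propan-2-yl]-5-methoxy-4-(methoxymethoxy)phenyl}prop-2-enoate | COc1cc(cc(OC)c1OC)[C@H](O)[C@H](CO[Si](C)(C)C(C)(C)C)c1cc(/C=C/C(=O)OC)cc(OC)c1OCOC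
A6 | alternative 2 | methyl 2-[5-bromo-3-methoxy-2-(3,4,5-trimethoxybenzyloxy)phenyl]-2-diazoacetate | COC(=O)C(=[N+]=[N-])c1cc(Br)cc(OC)c1OCc1cc(OC)c(OC)c(OC)c1
A7 | alternative 2 | methyl (2R,3S)-5-bromo-7-methoxy-2-(3,4,5-trimethoxyphenyl)-2,3-dihydro-1-benzofuran-3-carboxylate (cis) | COc1cc([C@@H]2Oc3c(OC)cc(Br)cc3[C@@H]2C(=O)OC)cc(OC)c1OC
A8 | alternative 3 | 4-bromo-2-[2-(tert-butyldimethylsilyloxy)-1-(4-methylphenylsulfonyl)ethyl]-6-methoxyphenol (racemic) | COc1cc(Br)cc(C(CO[Si](C)(C)C(C)(C)C)S(=O)(=O)c2ccc(C)cc2)c1O
A9 | alternative 3 | (2R,5R)-2,5-dimethyl-1-(3,4,5-trimethoxybenzyl)thiolan-1-ium trifluoromethanesulfonate | C[C@@H]1CC[C@@H](C)[S+]1Cc1cc(OC)c(OC)c(OC)c1.[O-]S(=O)(=O)C(F)(F)F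
A10 | alternative 3 | tert-butyl{[(2R,3S)-5-bromo-7-methoxy-2-(3,4,5-trimethoxyphenyl)-2,3-dihydro-1-benzofuran-3-yl]methoxy}dimethylsilane (trans) | COc1cc([C@@H]2Oc3c(OC)cc(Br)cc3[C@H]2CO[Si](C)(C)C(C)(C)C)cc(OC)c1OC
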